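This flask cannot hold more target than the substrate charged to it, yet the first equilibrium reckoning below asks for exactly that.

substrate 1.0 mM; solid reagent 5.00 mM; time 50 min

    intermediate ⇌ target + by-product (K1 = 0.0044 M, k1 = 0.00818 /s)
    solid reagent ⇌ partner, rate k2*(cs2 - [partner]) while solid is left; crystals form when [partner] > cs2 (cs2 = 0.37 mM, k2 = 0.00842 /s)
    substrate + partner ⇌ intermediate (K3 = 2600 /M, k3 = 535 /M/s)

- as a solid, counted per litre of solution: solid reagent
- at the start none of the solid reagent is in solution
- the reaction counts as stopped when no species that holds the substrate changes by six tenths of a point or more over the second half of the time
- run time (flask): 50 min

* at 50 min, what has stopped the reaction, if anything has (for what has run out or reacted, a solid counts together with what of it has only dissolved) (the partner has run out first / all of the substrate has reacted / forward and back rates have come level / it is still moving)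
* conversion of substrate at 50 min
* amount of target at 50 min, in percent of the substrate charged
* amount of intermediate at 50 min, in percent of the substrate charged

In the first instants no partner is in solution, and the solid reagent dissolves at 0.187 mM/min at most. At the charged amount of substrate, a dissolved partner is captured in about 1.87 s, forward rate alone, much faster than the dissolution time of 1.98 min, so in those instants partner is taken up soon after it dissolves.

In the middle, intermediate sheds target and by-product with a half-life of 1.41 min, forward rate alone. Capture and its undoing settle in about 2.48 s, faster than that shedding. Substrate and intermediate therefore behave as one pool, in pre-equilibrium.

Toward the end, if solid stands, partner rises to its solubility, and intermediate per substrate becomes 0.962. The pool constant 2.16 mM is the equilibrium constant of shedding times the intermediate's share of the pool. Target equals by-product, and the pool is what the target has not taken: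

target × target = pool constant × (substrate charged − target)

Leaving the whole charge in the pool gives target 1.47 mM, more than the 1.0 mM charged: the impossibility. So the same equation is rewritten and iterated, starting from target equal to the charge:

target = pool constant × substrate charged / (pool constant + target)

0.683 mM, then 0.759 mM, then 0.740 mM, then 0.745 mM

That leaves intermediate at 0.125 mM and substrate at 0.130 mM. The demand on the solid, counting target, intermediate and dissolved partner, is 1.24 mM, less than the 5.00 mM charged, so solid does stand. At the full rate that dissolution takes 6.63 min; the rate tapers as partner rises, but 50 min are allowed, so this reckoning commits to forward and back rates level.

The forecast reads forward and back rates have come level, conversion 86.9%, target 74.4% and intermediate 12.6%, on the ground that “solid remains and holds the partner”.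

The flask gives forward and back rates have come level, with conversion 86.9%, target 74.4% and intermediate 12.6%.

Target stops there because of the undoing of target + by-product into intermediate: the run without that way back reaches >99.9% of target, against 74.4% with it. The pool constant carries this to the lean flask with 1.2 mM of solid reagent, below the demand, where partner follows from the balance. Partner comes to 0.330 mM, the pool constant falls to 2.03 mM, and target becomes 0.735 mM. Going round once more gives partner 0.343 mM. The lean flask reads solid reagent 0%, partner 0.340 mM and target 73.7%.

The constants are assumed.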